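**Retrosynthetic overview**

Numbering follows tricyclo[5.3.1.0^1,5]undecane. The cyclopentane is C1–C5 (C3 bears CMe2OH, C4 is CMe2). The bicyclo[3.2.1]octanetrione is C1 and C5–C11 (C7–Me, C9–acyl, C11 is the one-carbon C=O bridge).
Endgame: the C9–acyl bond comes from O→C acyl transfer with (R)-2-methylbutanoic acid, and the side-chain OH from Markovnikov hydration of an isopropenyl group on C3.
Key disconnection, C1–C5 and C3–C4: the cyclopentane is grown from the cyclopropane C1–C2–C3 of spiro[2.5]octenedione 12 by radical insertion of the prenyl C5=C4 unit held on C7, which also closes the ring C1–C5–C6–C7–C11.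
Enabling feature: C1 is a quaternary carbon between the C10 and C11 carbonyls and carries C2H2–C3H(alkenyl), so it is an opened 2-alkenylcyclopropane-1,1-diacyl unit with a stabilised C1 radical; C6H2–C5H–C4Me2 on C7 (1,3 to C1 across C11) is a prenyl group.
12 comes from the resolved cyclopropane half-ester 5 and ketone 9 (C9–C10 by Claisen acylation, C7–C11 by dianion ring closure). Ring order: cyclopropane, six-membered ring, then both five-membered rings at once.

Key step: step 7

Assumption 1: 2 and 16 are bought as such (2 is also the 1,4-adduct of bromine to isoprene).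
Assumption 2: the less soluble salt with one enantiomer of 1-phenylethylamine holds the (1S,2S)-acid; the pairing is to be established on the first run.
Assumption 3: the cystine-derived catalyst is used as the matched enantiomer for C3 in step 7.

Step 1
Reactants: 1 dimethyl malonate; 2 (E)-1,4-dibromo-2-methylbut-2-ene
Product: 3 dimethyl 2-(prop-1-en-2-yl)cyclopropane-1,1-dicarboxylate (racemic)
Conditions: NaOMe (2.05 equiv), MeOH, 0 °C to reflux
Reagents that add atoms: none
Why: Double malonate alkylation (SN2 at the more reactive prenyl-type CH2Br next to the CH=, then 3-exo SN2′ closure on that CH with loss of the second bromide) is the standard route to 2-alkenylcyclopropane-1,1-diesters, and the one stereocentre forms racemic.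

Step 2
Reactants: 3 dimethyl 2-(prop-1-en-2-yl)cyclopropane-1,1-dicarboxylate
Product: 4 rel-(1S,2S)-1-(methoxycarbonyl)-2-(prop-1-en-2-yl)cyclopropane-1-carboxylic acid (racemic)
Conditions: KOH (1.0 equiv), MeOH, 0 °C to rt; then 1 M HCl
Reagents that add atoms: potassium hydroxide, [K+].[OH-]
Why: In this mono-saponification of a 2-substituted cyclopropane-1,1-diester the ester trans to the alkenyl group is the less hindered one and reacts first, which sets C1 relative to C2 (CO2H trans, CO2Me cis to isopropenyl).

Step 3
Reactants: 4 rel-(1S,2S)-1-(methoxycarbonyl)-2-(prop-1-en-2-yl)cyclopropane-1-carboxylic acid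
Product: 5 (1S,2S)-1-(methoxycarbonyl)-2-(prop-1-en-2-yl)cyclopropane-1-carboxylic acid
Conditions: 1-phenylethylamine (0.55 equiv) of the handedness required to crystallise the (1S,2S)-acid, EtOAc/i-PrOH, recrystallisation of the salt; then 1 M HCl, Et2O
Reagents that add atoms: none
Why: Classical resolution through diastereomeric ammonium salts supplies the absolute configuration of the cyclopropane, which is the only external source of chirality for the core.

Step 4
Reactants: 6 3-methylpentane-2,4-dione; 7 1-bromo-3-methylbut-2-ene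
Product: 9 3,6-dimethylhept-5-en-2-one (racemic), via 3-methyl-3-prenylpentane-2,4-dione 8 (not isolated)
Conditions: K2CO3 (1.2 equiv), EtOH, reflux
Reagents that add atoms: none
Why: C-alkylation of the β-diketone followed by in situ retro-Claisen deacetylation of the non-enolisable product by ethanol gives the methyl ketone, whose stereocentre is irrelevant because it is enolised in step 6.

Step 5
Reactants: 5 (1S,2S)-1-(methoxycarbonyl)-2-(prop-1-en-2-yl)cyclopropane-1-carboxylic acid; 9 3,6-dimethylhept-5-en-2-one
Product: 11 methyl (1S,2S)-1-(4,7-dimethyl-3-oxooct-6-enoyl)-2-(prop-1-en-2-yl)cyclopropane-1-carboxylate, via acid chloride 10 (not isolated)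
Conditions: (i) 1-chloro-N,N,2-trimethylprop-1-en-1-amine (1.1 equiv), CH2Cl2, 0 °C; (ii) 9 (2.1 equiv), LDA (2.1 equiv), THF, −78 °C, then crude 10; aq NH4Cl
Reagents that add atoms: none
Why: This is a crossed Claisen-type C-acylation of the kinetic (CH3-side) lithium enolate with an acid chloride made under neutral conditions, and it forms the C9–C10 bond without touching the cyclopropane stereocentres (second enolate equivalent as base for the β-diketone).

Step 6
Reactants: 11 methyl (1S,2S)-1-(4,7-dimethyl-3-oxooct-6-enoyl)-2-(prop-1-en-2-yl)cyclopropane-1-carboxylate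
Product: 12 (1S,3S,7S)-6-hydroxy-7-methyl-7-(3-methylbut-2-en-1-yl)-1-(prop-1-en-2-yl)spiro[2.5]oct-5-ene-4,8-dione
Conditions: LDA (3.0 equiv), THF, −78 to 0 °C; 1 M HCl; chromatography
Reagents that add atoms: none
Why: In this Dieckmann-type intramolecular acylation of the β-diketone dianion at its only γ-carbon, the isopropenyl group cis to the reacting ester shields one ring face, so the small methyl should end up syn and the prenyl anti to it (7S); the minor C7 epimer, which would lead to the enantiomeric core, is removed here.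

Step 7
Reactants: 12 (1S,3S,7S)-6-hydroxy-7-methyl-7-(3-methylbut-2-en-1-yl)-1-(prop-1-en-2-yl)spiro[2.5]oct-5-ene-4,8-dione
Product: 13 (1R,3R,5S,7S)-8-hydroxy-4,4,7-trimethyl-3-(prop-1-en-2-yl)tricyclo[5.3.1.0^1,5]undec-8-ene-10,11-dione
Conditions: N,N′-di-Boc-cystine dimethyl ester (20 mol %; enantiomer chosen for the (3R) product), 2,2-dimethoxy-2-phenylacetophenone (5 mol %), 365 nm LED, benzene (5 mM), 25 °C, argon
Reagents that add atoms: none
Why: The thiyl radical adds to the CH2 of the isopropenyl group and the tertiary cyclopropylcarbinyl radical cleaves the C1–C3 bond to the dicarbonyl-stabilised C1 radical and an allyl sulfide; C1 then adds to the prenyl CH (C5), the tertiary C4 radical adds to C3, and β-scission returns the thiyl radical and the isopropenyl group, so that C5 and C4 are inserted into the three-membered ring (three- to five-membered ring expansion). The closest known reaction type is the thiyl-radical-catalysed [3+2] cycloaddition of 2-vinylcyclopropane-1,1-dicarbonyl compounds with alkenes, including its variants with homochiral cysteine-derived thiyl catalysts. Both closures are 5-exo-trig: C1→C5 closes the ring C1–C5–C6–C7–C11 and C4→C3 closes the cyclopentane C1–C5. C1 and C5 are controlled by C7, because the prenyl group reaches the planar C1 radical only on its own ring face and only the exo C4 radical (H5 endo, cis ring fusion) can reach C3, while both cyclopropane stereocentres are erased after having done their relay work in step 6. C3 is the one centre that the cage hardly biases (the alkene can fold towards C10 or under the C11 carbonyl), so it is put under reagent control: the closure takes place while the homochiral thiyl residue sits on the carbon next to the accepting alkene, and the fold with the alkenyl group cis to C6 is the one needed. The step also needs chemoselective initiation (thiyl addition is reversible at both alkenes and only the cyclopropane opening is irreversible), attack at the CH end of the prenyl group (electrophilic radical on an electron-rich alkene, giving a tertiary radical) and a long-lived C4 radical (high dilution, catalytic disulfide, no hydrogen donor).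

Step 8
Reactants: 13 (1R,3R,5S,7S)-8-hydroxy-4,4,7-trimethyl-3-(prop-1-en-2-yl)tricyclo[5.3.1.0^1,5]undec-8-ene-10,11-dione
Product: 15 (1R,3S,5S,7S)-8-hydroxy-3-(2-hydroxypropan-2-yl)-4,4,7-trimethyltricyclo[5.3.1.0^1,5]undec-8-ene-10,11-dione, via tertiary hydroperoxide 14 (not isolated)
Conditions: Mn(dpm)3 (10 mol %), PhSiH3 (2 equiv), O2 (1 atm), i-PrOH/CH2Cl2, 0 °C; then PPh3
Reagents that add atoms: dioxygen, O=O
Why: Mukaiyama hydration transfers a hydrogen atom to the CH2 of the only isolated alkene and traps the tertiary radical with O2; no stereocentre is touched, and the cyclic 1,3-dione cannot chelate the metal.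

Step 9
Reactants: 15 (1R,3S,5S,7S)-8-hydroxy-3-(2-hydroxypropan-2-yl)-4,4,7-trimethyltricyclo[5.3.1.0^1,5]undec-8-ene-10,11-dione; 16 (R)-2-methylbutanoic acid
Product: 18 (1S,3S,5S,7S)-8-hydroxy-3-(2-hydroxypropan-2-yl)-4,4,7-trimethyl-9-[(2R)-2-methylbutanoyl]tricyclo[5.3.1.0^1,5]undec-8-ene-10,11-dione, via enol ester 17 (not isolated)
Conditions: DCC (1.1 equiv), DMAP (1.1 equiv), CH2Cl2, 0 °C to rt
Reagents that add atoms: none
Why: Steglich-type O-acylation of the acidic enol followed by DMAP-mediated O→C acyl transfer is the standard entry to 2-acylcyclohexane-1,3-diones; the hindered tertiary alcohol stays free, and the mild conditions should keep the α-stereocentre of the acyl group.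

**Compound list**

1 | dimethyl malonate | COC(=O)CC(=O)OC | starting material
2 | (E)-1,4-dibromo-2-methylbut-2-ene | BrC/C=C(\C)CBr | starting material
3 | dimethyl 2-(prop-1-en-2-yl)cyclopropane-1,1-dicarboxylate (racemic) | COC(=O)C1(CC1C(C)=C)C(=O)OC | intermediate
4 | rel-(1S,2S)-1-(methoxycarbonyl)-2-(prop-1-en-2-yl)cyclopropane-1-carboxylic acid (racemic; CO2H trans, CO2Me cis to isopropenyl) | CC(=C)C1CC1(C(=O)O)C(=O)OC | intermediate
5 | (1S,2S)-1-(methoxycarbonyl)-2-(prop-1-en-2-yl)cyclopropane-1-carboxylic acid | CC(=C)[C@@H]1C[C@]1(C(=O)O)C(=O)OC | intermediate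
6 | 3-methylpentane-2,4-dione | CC(=O)C(C)C(C)=O | starting material
7 | 1-bromo-3-methylbut-2-ene (prenyl bromide) | CC(C)=CCBr | starting material
8 | 3-methyl-3-(3-methylbut-2-en-1-yl)pentane-2,4-dione | CC(=O)C(C)(CC=C(C)C)C(C)=O | intermediate
9 | 3,6-dimethylhept-5-en-2-one (racemic) | CC(=O)C(C)CC=C(C)C | intermediate
10 | methyl (1R,2S)-1-(chlorocarbonyl)-2-(prop-1-en-2-yl)cyclopropane-1-carboxylate | CC(=C)[C@@H]1C[C@]1(C(=O)Cl)C(=O)OC | intermediate
11 | methyl (1S,2S)-1-(4,7-dimethyl-3-oxooct-6-enoyl)-2-(prop-1-en-2-yl)cyclopropane-1-carboxylate (both epimers at C4′) | CC(=C)[C@@H]1C[C@]1(C(=O)CC(=O)C(C)CC=C(C)C)C(=O)OC | intermediate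
12 | (1S,3S,7S)-6-hydroxy-7-methyl-7-(3-methylbut-2-en-1-yl)-1-(prop-1-en-2-yl)spiro[2.5]oct-5-ene-4,8-dione | CC(=C)[C@@H]1C[C@@]12C(=O)C=C(O)[C@](C)(CC=C(C)C)C2=O | intermediate
13 | (1R,3R,5S,7S)-8-hydroxy-4,4,7-trimethyl-3-(prop-1-en-2-yl)tricyclo[5.3.1.0^1,5]undec-8-ene-10,11-dione (isopropenyl cis to C6 and C11) | C1=C(O)[C@]2(C)C[C@H]3C(C)(C)[C@@H](C(C)=C)C[C@@]3(C1=O)C2=O | intermediate
14 | (1R,3S,5S,7S)-3-(2-hydroperoxypropan-2-yl)-8-hydroxy-4,4,7-trimethyltricyclo[5.3.1.0^1,5]undec-8-ene-10,11-dione | C1=C(O)[C@]2(C)C[C@H]3C(C)(C)[C@@H](C(C)(C)OO)C[C@@]3(C1=O)C2=O | intermediate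
15 | (1R,3S,5S,7S)-8-hydroxy-3-(2-hydroxypropan-2-yl)-4,4,7-trimethyltricyclo[5.3.1.0^1,5]undec-8-ene-10,11-dione | C1=C(O)[C@]2(C)C[C@H]3C(C)(C)[C@@H](C(C)(C)O)C[C@@]3(C1=O)C2=O | intermediate
16 | (R)-2-methylbutanoic acid | CC[C@@H](C)C(=O)O | starting material
17 | C8 enol (R)-2-methylbutanoate of 15 | C1=C(OC(=O)[C@H](C)CC)[C@]2(C)C[C@H]3C(C)(C)[C@@H](C(C)(C)O)C[C@@]3(C1=O)C2=O | intermediate
18 | (1S,3S,5S,7S)-8-hydroxy-3-(2-hydroxypropan-2-yl)-4,4,7-trimethyl-9-[(2R)-2-methylbutanoyl]tricyclo[5.3.1.0^1,5]undec-8-ene-10,11-dione | CC[C@@H](C)C(=O)C1=C(O)[C@]2(C)C[C@H]3C(C)(C)[C@@H](C(C)(C)O)C[C@@]3(C1=O)C2=O | target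

**Step count**

Total steps: 9. Longest linear sequence: 8 (steps 1, 2, 3, 5, 6, 7, 8, 9).

**Steps most likely to fail**

Step 7. The likely failure is poor facial selectivity in the second 5-exo closure. The required fold places the alkenyl group on the more crowded side under the C11 carbonyl, and reagent control may not override this. The C4 radical could also be intercepted before it closes. The fallback corrects C3 after ring formation instead of during it.
- It sets out from 12, which is ring-expanded with achiral diphenyl disulfide (20 mol %, 390 nm, benzene) to 13 together with its C3 epimer (1R,3S,5S,7S)-8-hydroxy-4,4,7-trimethyl-3-(prop-1-en-2-yl)tricyclo[5.3.1.0^1,5]undec-8-ene-10,11-dione F1.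
- The mixture goes through the conditions of step 8, F1 passing through the epimeric hydroperoxide F2 to the C3-epimeric alcohol F3, which is separated from 15.
- F3 is then epimerised at its unactivated tertiary C3–H by photochemical hydrogen-atom abstraction and return (tetrabutylammonium decatungstate 2 mol %, bis(2,4,6-triisopropylphenyl) disulfide 10 mol %, MeCN, 390 nm).
- The planar C3 radical should take up hydrogen from the bulky thiol on the open convex face, which is the face that carries H3 in 15. The route is rejoined at 15.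

Step 6. The hindered tertiary carbanion may attack the ester cis to the alkenyl group only slowly. Methoxide may reverse the closure (retro-Claisen). The facial selectivity at C7 may be low. Activated 12 may also drift to ring-opened isomers on standing. The fallback builds the quaternary centre by alkylation and closes the ring at the unhindered end.
- It sets out from acid chloride 10, which is C-acylated with the more substituted lithium enolate of butan-2-one (from (but-2-en-2-yloxy)trimethylsilane and MeLi, THF, −78 °C) to methyl (1S,2S)-1-(2-methyl-3-oxobutanoyl)-2-(prop-1-en-2-yl)cyclopropane-1-carboxylate F4.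
- The 2-methyl-1,3-diketone is prenylated at its central carbon (7, K2CO3, acetone) to methyl (1S,2S)-1-[2-acetyl-2,5-dimethylhex-4-enoyl]-2-(prop-1-en-2-yl)cyclopropane-1-carboxylate F5 (both epimers).
- The acetyl CH3, now the only enolisable position, closes on the ester (LDA, THF, −78 to 0 °C, Dieckmann-type). The 7S epimer, (1S,3R,7S)-6-hydroxy-7-methyl-7-(3-methylbut-2-en-1-yl)-1-(prop-1-en-2-yl)spiro[2.5]oct-5-ene-4,8-dione F6, is separated by chromatography.
- F6 differs from 12 only at the spiro centre, which the ring opening erases. Under the conditions of step 7 it rejoins the route at 13.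

Step 9. The reaction may stall at the enol ester, because C9 of the caged β-diketone is hindered, and the acyl α-stereocentre may erode during a slow acyl transfer. The fallback moves the acylation in front of the ring expansion, onto the flatter and less hindered monocyclic dione.
- It sets out from 12, which with 16, DCC and DMAP gives, through the enol ester F7, (1S,3R,7S)-6-hydroxy-7-methyl-5-[(2R)-2-methylbutanoyl]-7-(3-methylbut-2-en-1-yl)-1-(prop-1-en-2-yl)spiro[2.5]oct-5-ene-4,8-dione F8.
- The conditions of step 7 turn F8 into the acylated isopropenyl tricycle F9.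
- Mukaiyama hydration of F9 (stoichiometric Mn(dpm)3 if the β-triketone binds the catalyst), through the hydroperoxide F10 and PPh3, rejoins the route at 18.

Further compounds
F1 | step 7 | (1R,3S,5S,7S)-8-hydroxy-4,4,7-trimethyl-3-(prop-1-en-2-yl)tricyclo[5.3.1.0^1,5]undec-8-ene-10,11-dione (C3 epimer of 13) | C1=C(O)[C@]2(C)C[C@H]3C(C)(C)[C@H](C(C)=C)C[C@@]3(C1=O)C2=O
F2 | step 7 | C3 epimer of hydroperoxide 14 | C1=C(O)[C@]2(C)C[C@H]3C(C)(C)[C@H](C(C)(C)OO)C[C@@]3(C1=O)C2=O
F3 | step 7 | C3 epimer of alcohol 15 | C1=C(O)[C@]2(C)C[C@H]3C(C)(C)[C@H](C(C)(C)O)C[C@@]3(C1=O)C2=O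
F4 | step 6 | methyl (1S,2S)-1-(2-methyl-3-oxobutanoyl)-2-(prop-1-en-2-yl)cyclopropane-1-carboxylate | CC(=C)[C@@H]1C[C@]1(C(=O)C(C)C(C)=O)C(=O)OC
F5 | step 6 | methyl (1S,2S)-1-[2-acetyl-2,5-dimethylhex-4-enoyl]-2-(prop-1-en-2-yl)cyclopropane-1-carboxylate (both epimers) | CC(=C)[C@@H]1C[C@]1(C(=O)C(C)(CC=C(C)C)C(C)=O)C(=O)OC
F6 | step 6 | (1S,3R,7S)-6-hydroxy-7-methyl-7-(3-methylbut-2-en-1-yl)-1-(prop-1-en-2-yl)spiro[2.5]oct-5-ene-4,8-dione | CC(=C)[C@@H]1C[C@]12C(=O)C=C(O)[C@](C)(CC=C(C)C)C2=O
F7 | step 9 | C6 enol (R)-2-methylbutanoate of 12 | CC(=C)[C@@H]1C[C@@]12C(=O)C=C(OC(=O)[C@H](C)CC)[C@](C)(CC=C(C)C)C2=O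
F8 | step 9 | (1S,3R,7S)-6-hydroxy-7-methyl-5-[(2R)-2-methylbutanoyl]-7-(3-methylbut-2-en-1-yl)-1-(prop-1-en-2-yl)spiro[2.5]oct-5-ene-4,8-dione | CC[C@@H](C)C(=O)C1=C(O)[C@](C)(CC=C(C)C)C(=O)[C@]2(C[C@H]2C(C)=C)C1=O
F9 | step 9 | 8-hydroxy-4,4,7-trimethyl-9-[(2R)-2-methylbutanoyl]-3-(prop-1-en-2-yl)tricyclo[5.3.1.0^1,5]undec-8-ene-10,11-dione (core configured as in 18) | CC[C@@H](C)C(=O)C1=C(O)[C@]2(C)C[C@H]3C(C)(C)[C@@H](C(C)=C)C[C@@]3(C1=O)C2=O
F10 | step 9 | tertiary hydroperoxide of F9 | CC[C@@H](C)C(=O)C1=C(O)[C@]2(C)C[C@H]3C(C)(C)[C@@H](C(C)(C)OO)C[C@@]3(C1=O)C2=O
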